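The cut is the C2–C3 bond of the unbranched C23 acyl chain. C1 and C2 arrive as a malonate half ester that already carries the 2-phenylethyl ester oxygen and the benzene ring (the only ring, a spectator). C3–C23 arrive as a C21 acyl imidazolide. The feature exploited is the C2 methylene–C1 ester carbonyl unit next to an unfunctionalised methylene chain: a magnesium-mediated decarboxylative Claisen condensation should join the two pieces in one operation to the beta-keto ester, with the ester already in place. The C3 ketone is then removed by reduction, dehydration and hydrogenation.

Key step: step 3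

Remark on the chemistry: the target is achiral; the C3 carbinol centre that appears in step 4 is racemic and is removed again in step 5.

Step 1
Reactants: 1 Meldrum's acid (2,2-dimethyl-1,3-dioxane-4,6-dione); 2 2-phenylethanol
Product: 3 3-oxo-3-(2-phenylethoxy)propanoic acid (mono-2-phenylethyl malonate)
Conditions: 1 (1.05 equiv), toluene, 105 °C, 4 h; extraction into aq. NaHCO3, acidification, extraction
Reagents that add atoms: none
Why: Alcoholysis of Meldrum's acid: the alcohol opens the electrophilic cyclic acylal at one carbonyl and the hemiketal ester collapses with loss of acetone, a standard entry to malonic monoesters, and the acid is freed from neutral material (residual alcohol) by the bicarbonate extraction.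

Step 2
Reactants: 4 henicosanoic acid; 5 1,1'-carbonyldiimidazole
Product: 6 1-(1H-imidazol-1-yl)henicosan-1-one
Conditions: CDI (1.05 equiv), THF, 45 °C, 2 h, N2; concentrated and used crude
Reagents that add atoms: 1,1'-carbonyldiimidazole (compound 5), O=C(n1ccnc1)n1ccnc1
Why: N-Acylimidazole formation from a carboxylic acid and CDI is driven by loss of CO2 and is clean for saturated fatty acids; only a slight excess of CDI is used so that none is left to consume the malonate in step 3.

Step 3
Reactants: 6 1-(1H-imidazol-1-yl)henicosan-1-one; 3 3-oxo-3-(2-phenylethoxy)propanoic acid
Product: 9 2-phenylethyl 3-oxotricosanoate, via magnesium half-ester chelate 7 (not isolated), via magnesium acylmalonate chelate 8 (not isolated)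
Conditions: 3 (1.5 equiv), MgCl2 (1.5 equiv), Et3N (3 equiv), MeCN–THF, rt, 2 h; then 6 in THF, rt to 45 °C, 16 h; 1 M HCl work-up, NaHCO3 wash
Reagents that add atoms: none
Why: The divalent magnesium ion binds both carbonyl oxygens of the half ester, so Et3N can remove a C2 proton and form the chelated enolate–carboxylate 7; its carbon adds to the acyl imidazolide carbonyl and imidazolide is expelled (addition–elimination), giving the chelated acylmalonate 8, which loses CO2 on acidification to leave the beta-keto ester. The closest known reaction type is the Masamune–Claisen condensation of magnesium malonate half esters with N-acylimidazoles, here in its MgCl2/Et3N variant. The single new bond is C2–C3; no ring is closed and no stereocentre is formed. The step needs C- over O-acylation and single over double acylation: chelation holds the oxygens on magnesium so that carbon is the nucleophile, and 8 stays bound as an unreactive chelate until the quench, while the loss of CO2 makes the condensation irreversible. The saturated C21 acyl donor has no other reactive site, and the 2-phenylethyl ester meets only Et3N, so it should be neither cleaved nor exchanged.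

Step 4
Reactants: 9 2-phenylethyl 3-oxotricosanoate
Product: 10 2-phenylethyl 3-hydroxytricosanoate (racemic)
Conditions: NaBH4 (1 equiv), THF–EtOH (10:1), 0 °C, 30 min; aq. NH4Cl
Reagents that add atoms: none
Why: Chemoselective borohydride reduction of the ketone of a beta-keto ester (the ester is inert at 0 °C and the small alcohol content limits ester exchange); the C3 carbinol centre forms without control as a racemate, which does not matter because step 5 destroys it.

Step 5
Reactants: 10 2-phenylethyl 3-hydroxytricosanoate (racemic)
Product: 12 2-phenylethyl (2E)-tricos-2-enoate, via 3-mesyloxy ester 11 (not isolated)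
Conditions: MsCl, Et3N, CH2Cl2, 0 °C; then DBU, rt
Reagents that add atoms: none
Why: Mesylation followed by base-induced E1cB elimination of a beta-sulfonyloxy ester is a standard dehydration that should give the conjugated (E)-enoate; any Z or beta,gamma isomer converges to the same product in step 6.

Step 6
Reactants: 12 2-phenylethyl (2E)-tricos-2-enoate
Product: 13 2-phenylethyl tricosanoate
Conditions: H2 (1 atm), 10% Pd/C, EtOAc, rt
Reagents that add atoms: none
Why: Heterogeneous catalytic hydrogenation of a conjugated disubstituted alkene over zerovalent palladium on carbon is fast at 1 atm, while the ester C–O bond is homobenzylic, not benzylic, so it should not be hydrogenolysed, and the benzene ring is not reduced under these conditions.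

Compound list
1 | Meldrum's acid (2,2-dimethyl-1,3-dioxane-4,6-dione) | CC1(C)OC(=O)CC(=O)O1 | starting material
2 | 2-phenylethanol | OCCc1ccccc1 | starting material
3 | 3-oxo-3-(2-phenylethoxy)propanoic acid (mono-2-phenylethyl malonate) | OC(=O)CC(=O)OCCc1ccccc1 | intermediate
4 | henicosanoic acid | CCCCCCCCCCCCCCCCCCCCC(=O)O | starting material
5 | 1,1'-carbonyldiimidazole | O=C(n1ccnc1)n1ccnc1 | starting material
6 | 1-(1H-imidazol-1-yl)henicosan-1-one | CCCCCCCCCCCCCCCCCCCCC(=O)n1ccnc1 | intermediate
7 | magnesium enolate–carboxylate chelate of 3, formed in the flask | [Mg+2].[O-]C(=O)C=C([O-])OCCc1ccccc1 | intermediate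
8 | magnesium chelate of 2-henicosanoylmalonic acid mono(2-phenylethyl) ester (enolate–carboxylate), formed in the flask | [Mg+2].CCCCCCCCCCCCCCCCCCCCC([O-])=C(C(=O)[O-])C(=O)OCCc1ccccc1 | intermediate
9 | 2-phenylethyl 3-oxotricosanoate | CCCCCCCCCCCCCCCCCCCCC(=O)CC(=O)OCCc1ccccc1 | intermediate
10 | 2-phenylethyl 3-hydroxytricosanoate, racemic at C3 | CCCCCCCCCCCCCCCCCCCCC(O)CC(=O)OCCc1ccccc1 | intermediate
11 | 2-phenylethyl 3-(methanesulfonyloxy)tricosanoate, racemic at C3, formed in the flask | CCCCCCCCCCCCCCCCCCCCC(OS(C)(=O)=O)CC(=O)OCCc1ccccc1 | intermediate
12 | 2-phenylethyl (2E)-tricos-2-enoate | CCCCCCCCCCCCCCCCCCCC/C=C/C(=O)OCCc1ccccc1 | intermediate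
13 | 2-phenylethyl tricosanoate (achiral) | CCCCCCCCCCCCCCCCCCCCCCC(=O)OCCc1ccccc1 | target

Total step count: 6
Longest linear sequence: 5 steps (4 to 6 to 9 to 10 to 12 to 13; the branch from 1 and 2 through 3 is equally long)

Steps most likely to fail

1. Step 3. The waxy acyl imidazolide may react slowly with the partly heterogeneous magnesium enolate. Moisture, or acyl transfer to oxygen or to the carboxylate, could then win and return 4 after work-up, or the half ester could lose CO2 before it is acylated. Fallback by the acylketene route: setting out from 4, the acid would be coupled to Meldrum's acid 1 with DCC and DMAP in CH2Cl2 at 0 °C to rt to give 5-(1-hydroxyhenicosylidene)-2,2-dimethyl-1,3-dioxane-4,6-dione F1. Heating this with 2-phenylethanol 2 in toluene at 110 °C should expel acetone and CO2, and the alcohol should trap the resulting acylketene. The route is rejoined at 9.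

2. Step 5. Elimination may stall at the mesylate, or the base may cause retro-aldol-type cleavage or chloride substitution in place of clean loss of methanesulfonate. Fallback by thioketal reduction, which bypasses the alcohol and the alkene: setting out from 9, the ketone would be converted with ethane-1,2-dithiol and BF3·OEt2 in CH2Cl2 at rt into 2-phenylethyl 2-(2-icosyl-1,3-dithiolan-2-yl)acetate F2. Desulfurisation with neutral-washed Raney Ni in THF at 60 °C (Mozingo reduction) should give the C3 methylene directly. The route is rejoined at 13.

3. Step 1. The half ester may lose CO2 thermally as it forms, or react a second time with the alcohol, so that neutral ester by-products replace the acid. Fallback by a protected malonate: setting out from 2, the alcohol would be esterified with commercial 3-tert-butoxy-3-oxopropanoic acid under Steglich conditions (DCC, DMAP, CH2Cl2, 0 °C to rt) to give tert-butyl 2-phenylethyl malonate F3. Treatment with CF3CO2H in CH2Cl2 at rt should remove the tert-butyl group as isobutene without heat. The route is rejoined at 3.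

Further compounds
F1 | step 3 | 5-(1-hydroxyhenicosylidene)-2,2-dimethyl-1,3-dioxane-4,6-dione | CCCCCCCCCCCCCCCCCCCCC(O)=C1C(=O)OC(C)(C)OC1=O
F2 | step 5 | 2-phenylethyl 2-(2-icosyl-1,3-dithiolan-2-yl)acetate | CCCCCCCCCCCCCCCCCCCCC1(CC(=O)OCCc2ccccc2)SCCS1
F3 | step 1 | tert-butyl 2-phenylethyl malonate | CC(C)(C)OC(=O)CC(=O)OCCc1ccccc1
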